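**Direct plan and its weak points**

A direct plan would make ring A as the resorcylate methyl 2,4-dihydroxy-3-(3-methylbut-2-enyl)benzoate A1 by a Michael–Claisen [3+3] annulation of a γ-prenylated acetoacetate with a propiolate.
It would then mask the 4-hydroxyl as a MOM ether and methylate the 2-hydroxyl to reach the benzoate A2, C-prenylate a para-acylphenol and protect it as the MOM ether A3, join A2 and A3 by crossed Claisen condensation to the doubly protected diketone A4 and unmask both phenols with acid.
Its weakest step would be the ring closure that gives A1: the second carbanion is activated by one carbonyl only, the annulation has no close precedent, and everything downstream rests on it, so ring A would be left to chance.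
The second would be the ortho-C-prenylation of a phenoxide: O- against C-alkylation and double alkylation would make a poor step of one that only attaches five carbons.
The third would be the protecting-group work: four of eight steps (two MOM ethers on, the O-methylation they make necessary, two MOM ethers off) would add nothing to the skeleton.
The last of them would expose both ortho-prenylphenols set free from A4 to acid on the finished, most precious compound, where closure to chromans threatens.

**Plan of the new route**

Feature used: in ring A the carbons C2'(OMe)–C3'(prenyl)–C4'(OH)–C5'(H) are the O–C(prenyl)–O–CH unit of the methyl enol ether of 2-prenylcyclohexane-1,3-dione, and in ring B C2(H)–C3(prenyl)–C4(OH)–C5(H) is the dienol of 2-prenylcyclohex-2-enone; C1'/C6' and C1/C6 are the two carbons of an ethynyl ketone.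
The retrosynthesis cuts C1'–C2' and C5'–C6' of ring A and C1–C2 and C5–C6 of ring B, each by Diels–Alder addition of a silyloxycyclohexadiene to an ynone followed by loss of ethene (Alder–Rickert reaction), and the bridge bond CH2–C(=O) on the ring B side.
Order: ring A first (step 3), then the three-carbon bridge, ring B last (step 7) on the finished bridge; two finished arenes are never coupled.
Both prenyl groups come from one C-alkylation of a symmetrical dione, so no arene is prenylated; OMe and OH of ring A are told apart as enol ether and silyl enol ether before the ring is aromatic.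
No step serves protection alone: the silyl groups go on and come off within the cycloaddition steps under far milder acid than MOM cleavage needs, and the untested [3+3] annulation is gone.

Key step: step 3

Remark: the target has no stereocentre; 1,3-diones are drawn as diketones although they will be largely enolised, and the enol silyl ethers that occur in passing are drawn as Z isomers, their geometry being lost on hydrolysis.

**Route**

Step 1
Reactants: 1 cyclohexane-1,3-dione; 2 prenyl bromide (1-bromo-3-methylbut-2-ene)
Product: 3 2-(3-methylbut-2-enyl)cyclohexane-1,3-dione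
Conditions: KOH (1.0 equiv), H2O, 0 °C; 2 (1.05 equiv), rt; dilute HCl to pH 3
Reagents that add atoms: none
Why: C-alkylation (SN2) of the potassium enolate of a cyclic 1,3-dione by a primary allylic bromide in water, where hydrogen bonding to the enolate oxygens favours attack through carbon, and since the dione is symmetrical C2 is the only carbon site and no regioisomer can form.

Step 2
Reactants: 3 2-(3-methylbut-2-enyl)cyclohexane-1,3-dione
Product: 4 3-methoxy-2-(3-methylbut-2-enyl)cyclohex-2-en-1-one
Conditions: Me2SO4 (1.2 equiv), K2CO3 (1.5 equiv), acetone, reflux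
Reagents that add atoms: dimethyl sulfate, COS(=O)(=O)OC
Why: O-methylation of the dione enolate by a hard electrophile (enol ether formation) should give a single vinylogous ester because the two carbonyl groups of 3 are equivalent, while C-methylation at the already substituted C2 is disfavoured and base avoids the acid-induced closure of the enol onto the prenyl group.

Step 3
Reactants: 4 3-methoxy-2-(3-methylbut-2-enyl)cyclohex-2-en-1-one; 5 but-3-yn-2-one
Product: 9 1-[4-hydroxy-2-methoxy-3-(3-methylbut-2-enyl)phenyl]ethanone, via silyl dienol ether 6 (not isolated), via bicyclic adduct 7 (not isolated), via aryl silyl ether 8 (not isolated)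
Conditions: LiN(i-Pr)2 (1.1 equiv), THF, −78 °C; Me3SiCl (1.2 equiv), −78 °C to rt; pentane, filtration, evaporation; 5 (1.5 equiv), toluene, 60 °C, then 130–140 °C (sealed tube); citric acid, MeOH–H2O, rt
Reagents that add atoms: none
Why: Kinetic deprotonation of the vinylogous ester at C6 and O-silylation should give the 1-methoxy-3-silyloxy diene 6, which adds to the ynone in a [4+2] cycloaddition; the bicyclo[2.2.2]octadiene 7 then loses its saturated two-carbon bridge as ethene in a retro-[4+2] step (Alder–Rickert reaction) and the aryl silyl ether 8 is hydrolysed on work-up. The closest known reaction type is the Alder–Rickert synthesis of 4-hydroxy-2-methoxyaryl carbonyl compounds from 1-methoxy-3-(trimethylsilyloxy)cyclohexa-1,3-dienes and acetylenic esters or ketones. Ring A is closed by intermolecular cycloaddition, which forms C1'–C2' and C5'–C6' in one operation, and it becomes aromatic by cycloreversion and not by elimination, so that the methoxy group at the bridgehead is kept. No stereocentre has to be controlled, since the two bridgehead centres of racemic 7 vanish on aromatisation. The step needs regioselectivity, which should be secured because the methoxy group at the diene terminus and the silyloxy group at C3 both raise the HOMO coefficient at the unsubstituted terminus C4, which bonds to the β-carbon of the ynone, so that the acetyl group ends ortho to OMe and para to the silyloxy group with the prenyl group locked between the two oxygens. It also needs chemoselectivity for the diene over the trisubstituted prenyl alkene, which is neither activated nor part of a diene.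

Step 4
Reactants: 9 1-[4-hydroxy-2-methoxy-3-(3-methylbut-2-enyl)phenyl]ethanone; 10 ethyl 3-(trimethylsilyl)prop-2-ynoate
Product: 11 1-[4-hydroxy-2-methoxy-3-(3-methylbut-2-enyl)phenyl]-5-(trimethylsilyl)pent-4-yne-1,3-dione
Conditions: LiN(SiMe3)2 (3.3 equiv), THF, −78 °C; 10 (1.2 equiv), −78 to 0 °C; cold 1 M HCl to pH 4
Reagents that add atoms: none
Why: Claisen-type C-acylation of the lithium enolate of the methyl ketone (as its phenoxide–enolate dianion) by an alkynoate ester, in which the silyl group shields the β-carbon from conjugate addition and deprotonation of the product 1,3-dione by the third equivalent of base drives the reaction, forms the CH2–C(=O) bond of the bridge on the ring B side.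

Step 5
Reactants: 11 1-[4-hydroxy-2-methoxy-3-(3-methylbut-2-enyl)phenyl]-5-(trimethylsilyl)pent-4-yne-1,3-dione
Product: 12 1-[4-hydroxy-2-methoxy-3-(3-methylbut-2-enyl)phenyl]pent-4-yne-1,3-dione
Conditions: n-Bu4NF (1.1 equiv), AcOH (1.5 equiv), THF, −20 to 0 °C; used at once
Reagents that add atoms: none
Why: Fluoride-induced protodesilylation of an alkynylsilane, buffered with acetic acid so that the 1,3-dione and the phenol stay protonated and the enol oxygen does not add to the freed ynone.

Step 6
Reactants: 4 3-methoxy-2-(3-methylbut-2-enyl)cyclohex-2-en-1-one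
Product: 13 2-(3-methylbut-2-enyl)cyclohex-2-en-1-one
Conditions: i-Bu2AlH (1.2 equiv), toluene, −78 °C; then 1 M HCl, THF, 0 °C to rt
Reagents that add atoms: none
Why: Stork–Danheiser 1,3-carbonyl transposition, in which 1,2-reduction of the vinylogous ester and acid-induced hydrolysis of the enol ether with loss of water should give the 2-substituted enone, the cold dilute acid leaving the prenyl alkene untouched.

Step 7
Reactants: 13 2-(3-methylbut-2-enyl)cyclohex-2-en-1-one; 12 1-[4-hydroxy-2-methoxy-3-(3-methylbut-2-enyl)phenyl]pent-4-yne-1,3-dione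
Product: 18 1-[4-hydroxy-2-methoxy-3-(3-methylbut-2-enyl)phenyl]-3-[4-hydroxy-3-(3-methylbut-2-enyl)phenyl]propane-1,3-dione, via silyl dienol ether 14 (not isolated), via bis-silylated ynedione 15 (not isolated), via bicyclic adduct 16 (not isolated), via tris-silyl ether 17 (not isolated)
Conditions: 13 (2.5 equiv): LiN(i-Pr)2, THF, −78 °C; Me3SiCl; pentane, filtration, evaporation (14); 12: MeC(OSiMe3)=NSiMe3 (2.2 equiv), toluene, rt; then 14, 90 °C, then 130–140 °C (sealed tube); citric acid, MeOH–H2O, rt
Reagents that add atoms: none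
Why: A second Alder–Rickert reaction, in which the kinetic cross-conjugated silyl dienol ether 14 should add through its silyl enol ether terminus to the terminal carbon of the ynone of 15 (the silyloxy group outweighs the alkyl-bearing diene carbon, para orientation), 16 loses ethene and mild acid removes the three silyl groups, while the prior silylation keeps the OH groups from protonating the diene and blocks closure of the enol oxygen onto the ynone.

**Compound list**

1 | cyclohexane-1,3-dione | O=C1CCCC(=O)C1 | starting material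
2 | prenyl bromide (1-bromo-3-methylbut-2-ene) | CC(C)=CCBr | starting material
3 | 2-(3-methylbut-2-enyl)cyclohexane-1,3-dione | CC(C)=CCC1C(=O)CCCC1=O | intermediate
4 | 3-methoxy-2-(3-methylbut-2-enyl)cyclohex-2-en-1-one | COC1=C(CC=C(C)C)C(=O)CCC1 | intermediate
5 | but-3-yn-2-one | CC(=O)C#C | starting material
6 | 1-methoxy-2-(3-methylbut-2-enyl)-3-(trimethylsilyloxy)cyclohexa-1,3-diene | COC1=C(CC=C(C)C)C(O[Si](C)(C)C)=CCC1 | intermediate (not isolated)
7 | 1-[1-methoxy-6-(3-methylbut-2-enyl)-5-(trimethylsilyloxy)bicyclo[2.2.2]octa-2,5-dien-2-yl]ethanone (racemic, relative configuration fixed by the bicycle) | CC(=O)C1=CC2CCC1(OC)C(CC=C(C)C)=C2O[Si](C)(C)C | intermediate (not isolated)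
8 | 1-[2-methoxy-3-(3-methylbut-2-enyl)-4-(trimethylsilyloxy)phenyl]ethanone | COc1c(CC=C(C)C)c(O[Si](C)(C)C)ccc1C(C)=O | intermediate (not isolated)
9 | 1-[4-hydroxy-2-methoxy-3-(3-methylbut-2-enyl)phenyl]ethanone | COc1c(CC=C(C)C)c(O)ccc1C(C)=O | intermediate
10 | ethyl 3-(trimethylsilyl)prop-2-ynoate | CCOC(=O)C#C[Si](C)(C)C | starting material
11 | 1-[4-hydroxy-2-methoxy-3-(3-methylbut-2-enyl)phenyl]-5-(trimethylsilyl)pent-4-yne-1,3-dione | COc1c(C(=O)CC(=O)C#C[Si](C)(C)C)ccc(O)c1CC=C(C)C | intermediate
12 | 1-[4-hydroxy-2-methoxy-3-(3-methylbut-2-enyl)phenyl]pent-4-yne-1,3-dione | COc1c(C(=O)CC(=O)C#C)ccc(O)c1CC=C(C)C | intermediate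
13 | 2-(3-methylbut-2-enyl)cyclohex-2-en-1-one | CC(C)=CCC1=CCCCC1=O | intermediate
14 | 2-(3-methylbut-2-enyl)-3-(trimethylsilyloxy)cyclohexa-1,3-diene | CC(C)=CCC1=CCCC=C1O[Si](C)(C)C | intermediate (not isolated)
15 | (Z)-1-[2-methoxy-3-(3-methylbut-2-enyl)-4-(trimethylsilyloxy)phenyl]-1-(trimethylsilyloxy)pent-1-en-4-yn-3-one (one of two interconverting O-silyl isomers) | COc1c(/C(O[Si](C)(C)C)=C/C(=O)C#C)ccc(O[Si](C)(C)C)c1CC=C(C)C | intermediate (not isolated)
16 | (Z)-3-[2-methoxy-3-(3-methylbut-2-enyl)-4-(trimethylsilyloxy)phenyl]-1-[6-(3-methylbut-2-enyl)-5-(trimethylsilyloxy)bicyclo[2.2.2]octa-2,5-dien-2-yl]-3-(trimethylsilyloxy)prop-2-en-1-one (racemic) | COc1c(/C(O[Si](C)(C)C)=C/C(=O)C2=CC3CCC2C(CC=C(C)C)=C3O[Si](C)(C)C)ccc(O[Si](C)(C)C)c1CC=C(C)C | intermediate (not isolated)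
17 | (Z)-3-[2-methoxy-3-(3-methylbut-2-enyl)-4-(trimethylsilyloxy)phenyl]-1-[3-(3-methylbut-2-enyl)-4-(trimethylsilyloxy)phenyl]-3-(trimethylsilyloxy)prop-2-en-1-one | COc1c(/C(O[Si](C)(C)C)=C/C(=O)c2ccc(O[Si](C)(C)C)c(CC=C(C)C)c2)ccc(O[Si](C)(C)C)c1CC=C(C)C | intermediate (not isolated)
18 | 1-[4-hydroxy-2-methoxy-3-(3-methylbut-2-enyl)phenyl]-3-[4-hydroxy-3-(3-methylbut-2-enyl)phenyl]propane-1,3-dione (no stereocentres) | COc1c(C(=O)CC(=O)c2ccc(O)c(CC=C(C)C)c2)ccc(O)c1CC=C(C)C | target

**Step count and risks**

Total steps: 7. Longest linear sequence: 6 (steps 1, 2, 3, 4, 5, 7); step 6 is a one-step branch from 4.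

Steps most likely to fail:

1. Step 7. The singly activated diene 14 may add too slowly, or in both orientations if the silyloxy group does not clearly outweigh the prenyl-bearing diene carbon, and the silylated ynedione may decay at the temperature needed for ethene loss, all on the most advanced material. The fallback reverses the order in which the rings are made, so that the last cycloaddition uses the doubly biased diene 6 and any regioisomer of ring B is removed early on cheap material. It sets out from 13: diene 14 and but-3-yn-2-one 5 should give, by the same cycloaddition and ethene loss, the bicyclic adduct 1-[6-(3-methylbut-2-enyl)-5-(trimethylsilyloxy)bicyclo[2.2.2]octa-2,5-dien-2-yl]ethanone F1, the aryl silyl ether 1-[3-(3-methylbut-2-enyl)-4-(trimethylsilyloxy)phenyl]ethanone F2 and, after dilute acid, 1-[4-hydroxy-3-(3-methylbut-2-enyl)phenyl]ethanone F3. Acylation of F3 with 10 as in step 4 should give 1-[4-hydroxy-3-(3-methylbut-2-enyl)phenyl]-5-(trimethylsilyl)pent-4-yne-1,3-dione F4, and buffered fluoride as in step 5 should give 1-[4-hydroxy-3-(3-methylbut-2-enyl)phenyl]pent-4-yne-1,3-dione F5. Silylation with MeC(OSiMe3)=NSiMe3 should give (Z)-1-[3-(3-methylbut-2-enyl)-4-(trimethylsilyloxy)phenyl]-1-(trimethylsilyloxy)pent-1-en-4-yn-3-one F6, which is heated with diene 6 (made from 4 as in step 3). This should lead through the adduct (Z)-1-[1-methoxy-6-(3-methylbut-2-enyl)-5-(trimethylsilyloxy)bicyclo[2.2.2]octa-2,5-dien-2-yl]-3-[3-(3-methylbut-2-enyl)-4-(trimethylsilyloxy)phenyl]-3-(trimethylsilyloxy)prop-2-en-1-one F7 and the tris-silyl ether (Z)-1-[2-methoxy-3-(3-methylbut-2-enyl)-4-(trimethylsilyloxy)phenyl]-3-[3-(3-methylbut-2-enyl)-4-(trimethylsilyloxy)phenyl]-3-(trimethylsilyloxy)prop-2-en-1-one F8 to the target after mild acid. The fallback comes back to the route at 18.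

2. Step 5. Once the alkyne is free, the enol oxygen of the 1,3-dione may add to it (closure to a 4-pyranone), or fluoride or acetate may add to the terminal ynone. The fallback brings in the three-carbon unit without silicon and creates the dione last under neutral conditions. It sets out from 9: the dianion (LiN(i-Pr)2, 2.1 equiv, THF, −78 °C) should add to prop-2-ynal to give racemic 3-hydroxy-1-[4-hydroxy-2-methoxy-3-(3-methylbut-2-enyl)phenyl]pent-4-yn-1-one F9, and MnO2 in CH2Cl2 should oxidise the propargylic alcohol to the dione. The fallback comes back to the route at 12.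

3. Step 4. The phenoxide–enolate may add to the β-carbon of the alkynoate, the ethoxide set free may attack the alkynylsilane, or acylation may stop short because the product consumes base. The fallback replaces acylation by aldol addition and oxidation. It sets out from 9: the same dianion should add to the aldehyde carbon of 3-(trimethylsilyl)prop-2-ynal, with no alkoxide released, to give racemic 3-hydroxy-1-[4-hydroxy-2-methoxy-3-(3-methylbut-2-enyl)phenyl]-5-(trimethylsilyl)pent-4-yn-1-one F10, which MnO2 in CH2Cl2 should oxidise to the dione. The fallback comes back to the route at 11.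

Further compounds
F1 | step 7 | 1-[6-(3-methylbut-2-enyl)-5-(trimethylsilyloxy)bicyclo[2.2.2]octa-2,5-dien-2-yl]ethanone (racemic) | CC(=O)C1=CC2CCC1C(CC=C(C)C)=C2O[Si](C)(C)C
F2 | step 7 | 1-[3-(3-methylbut-2-enyl)-4-(trimethylsilyloxy)phenyl]ethanone | CC(=O)c1ccc(O[Si](C)(C)C)c(CC=C(C)C)c1
F3 | step 7 | 1-[4-hydroxy-3-(3-methylbut-2-enyl)phenyl]ethanone | CC(=O)c1ccc(O)c(CC=C(C)C)c1
F4 | step 7 | 1-[4-hydroxy-3-(3-methylbut-2-enyl)phenyl]-5-(trimethylsilyl)pent-4-yne-1,3-dione | CC(C)=CCc1cc(C(=O)CC(=O)C#C[Si](C)(C)C)ccc1O
F5 | step 7 | 1-[4-hydroxy-3-(3-methylbut-2-enyl)phenyl]pent-4-yne-1,3-dione | CC(C)=CCc1cc(C(=O)CC(=O)C#C)ccc1O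
F6 | step 7 | (Z)-1-[3-(3-methylbut-2-enyl)-4-(trimethylsilyloxy)phenyl]-1-(trimethylsilyloxy)pent-1-en-4-yn-3-one | CC(C)=CCc1cc(/C(O[Si](C)(C)C)=C/C(=O)C#C)ccc1O[Si](C)(C)C
F7 | step 7 | (Z)-1-[1-methoxy-6-(3-methylbut-2-enyl)-5-(trimethylsilyloxy)bicyclo[2.2.2]octa-2,5-dien-2-yl]-3-[3-(3-methylbut-2-enyl)-4-(trimethylsilyloxy)phenyl]-3-(trimethylsilyloxy)prop-2-en-1-one (racemic) | O=C(/C=C(\O[Si](C)(C)C)c1ccc(O[Si](C)(C)C)c(CC=C(C)C)c1)C1=CC2CCC1(OC)C(CC=C(C)C)=C2O[Si](C)(C)C
F8 | step 7 | (Z)-1-[2-methoxy-3-(3-methylbut-2-enyl)-4-(trimethylsilyloxy)phenyl]-3-[3-(3-methylbut-2-enyl)-4-(trimethylsilyloxy)phenyl]-3-(trimethylsilyloxy)prop-2-en-1-one | COc1c(C(=O)/C=C(\O[Si](C)(C)C)c2ccc(O[Si](C)(C)C)c(CC=C(C)C)c2)ccc(O[Si](C)(C)C)c1CC=C(C)C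
F9 | step 5 | 3-hydroxy-1-[4-hydroxy-2-methoxy-3-(3-methylbut-2-enyl)phenyl]pent-4-yn-1-one (racemic) | COc1c(C(=O)CC(O)C#C)ccc(O)c1CC=C(C)C
F10 | step 4 | 3-hydroxy-1-[4-hydroxy-2-methoxy-3-(3-methylbut-2-enyl)phenyl]-5-(trimethylsilyl)pent-4-yn-1-one (racemic) | COc1c(C(=O)CC(O)C#C[Si](C)(C)C)ccc(O)c1CC=C(C)C
A1 | direct plan | methyl 2,4-dihydroxy-3-(3-methylbut-2-enyl)benzoate | COC(=O)c1ccc(O)c(CC=C(C)C)c1O
A2 | direct plan | methyl 2-methoxy-4-(methoxymethoxy)-3-(3-methylbut-2-enyl)benzoate | COCOc1ccc(C(=O)OC)c(OC)c1CC=C(C)C
A3 | direct plan | 1-[4-(methoxymethoxy)-3-(3-methylbut-2-enyl)phenyl]ethanone | CC(=O)c1ccc(OCOC)c(CC=C(C)C)c1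
A4 | direct plan | 1-[2-methoxy-4-(methoxymethoxy)-3-(3-methylbut-2-enyl)phenyl]-3-[4-(methoxymethoxy)-3-(3-methylbut-2-enyl)phenyl]propane-1,3-dione | COCOc1ccc(C(=O)CC(=O)c2ccc(OCOC)c(CC=C(C)C)c2)c(OC)c1CC=C(C)C
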